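**Retrosynthetic overview**
- Erylatissin C ⇐ its 7,3'-bis(silyl) ether; buffered fluoride deprotection comes last so that C2 is not disturbed.
- Ring C ⇐ a racemic 2-aryl-4-methylidene-4H-1,3-benzodioxine. The C2–C3 bond is made by a catalytic enantioselective 1,3 O-to-C (Petasis–Ferrier) rearrangement that turns the 1,3-dioxine ring into the pyranone ring and sets C2 in the same operation.
- Enabling feature: C2 carries both O1 and the 4-methoxyaryl ring B, so it is a latent oxocarbenium carbon; C3 is α to the C4 carbonyl group on ring A, so it is a latent enol carbon. In the precursor the future carbonyl oxygen is still bonded to C2.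
- Enol acetal ⇐ Petasis methylenation of a 2-aryl-4H-1,3-benzodioxin-4-one ⇐ acetalisation of 4-silyloxysalicylic acid (ring A) with the ring B aldehyde. The aldehyde ⇐ 3-bromo-4,5-dihydroxybenzaldehyde by selective 4-O-methylation, silylation and Stille prenylation.
- Ring order: rings A and B are bought; the 1,3-dioxine ring is closed first (step 5) and is converted into ring C in step 7.

Key step: step 7

Abbreviations: TBS = tert-butyldimethylsilyl; prenyl = 3-methylbut-2-en-1-yl; Cp = cyclopentadienyl.

Assumption: the sense of induction of the chiral acid in step 7 cannot be predicted for this new substrate class; the catalyst is defined as the enantiomer that gives the 2S flavanone, and the first trial settles the choice.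

**Step 1**
Reactants: 1 3-bromo-4,5-dihydroxybenzaldehyde
Product: 2 3-bromo-5-hydroxy-4-methoxybenzaldehyde
Conditions: MeI (1.05 equiv), Li2CO3 (1.1 equiv), DMF, 40 °C
Reagents that add atoms: iodomethane, CI
Why: Williamson O-methylation under a weak base: the 4-OH, para to the formyl group and ortho to bromine, is the more acidic phenol, so mainly the 4-phenoxide should form and be methylated while the 5-OH stays free.

**Step 2**
Reactants: 2 3-bromo-5-hydroxy-4-methoxybenzaldehyde
Product: 3 3-bromo-5-[(tert-butyldimethylsilyl)oxy]-4-methoxybenzaldehyde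
Conditions: TBSCl, imidazole, DMF, rt
Reagents that add atoms: tert-butyldimethylsilyl chloride, CC(C)(C)[Si](C)(C)Cl
Why: Standard imidazole-promoted silylation of a phenol; the silyl ether masks the one free phenol of ring B through the organometallic and acidic steps and is removable by fluoride at the end.

**Step 3**
Reactants: 3 3-bromo-5-[(tert-butyldimethylsilyl)oxy]-4-methoxybenzaldehyde
Product: 4 3-[(tert-butyldimethylsilyl)oxy]-4-methoxy-5-(3-methylbut-2-en-1-yl)benzaldehyde
Conditions: tributyl(prenyl)stannane (1.3 equiv), Pd(PPh3)4 (5 mol %), toluene, 110 °C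
Reagents that add atoms: tributyl(3-methylbut-2-en-1-yl)stannane, CCCC[Sn](CCCC)(CCCC)CC=C(C)C
Why: Stille coupling: oxidative addition of zerovalent palladium into the aryl C–Br bond, transmetalation from tin and reductive elimination at the less substituted allyl terminus should give the linear prenyl arene under neutral conditions that leave the aldehyde and the silyl ether untouched.

**Step 4**
Reactants: 5 2,4-dihydroxybenzoic acid
Product: 7 4-[(tert-butyldimethylsilyl)oxy]-2-hydroxybenzoic acid, via bis-silylated silyl ester 6 (not isolated)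
Conditions: TBSCl (2.2 equiv), imidazole, DMF, 0 °C → rt; then AcOH–THF–H2O (3:1:1), rt
Reagents that add atoms: tert-butyldimethylsilyl chloride, CC(C)(C)[Si](C)(C)Cl
Why: Silylation of the carboxylic acid and of the unhindered 4-OH (the 2-OH is held in a hydrogen bond to the carbonyl group), followed by selective hydrolysis of the far more labile silyl ester in aqueous acetic acid, to which the aryl silyl ether is stable.

**Step 5**
Reactants: 4 3-[(tert-butyldimethylsilyl)oxy]-4-methoxy-5-(3-methylbut-2-en-1-yl)benzaldehyde; 7 4-[(tert-butyldimethylsilyl)oxy]-2-hydroxybenzoic acid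
Product: 9 rac-7-[(tert-butyldimethylsilyl)oxy]-2-[3-[(tert-butyldimethylsilyl)oxy]-4-methoxy-5-(3-methylbut-2-en-1-yl)phenyl]-4H-1,3-benzodioxin-4-one, via bis(trimethylsilyl) derivative 8 (not isolated)
Conditions: 7, (Me3Si)2NH, THF, 65 °C, then evaporate; 4, TMSOTf (0.15 equiv), CH2Cl2, −78 → −20 °C; pyridine, then aq. NaHCO3
Reagents that add atoms: none
Why: TMSOTf-catalysed silyl-transfer acetalisation of a bis-silylated hydroxy acid with an aldehyde, the standard entry to 1,3-dioxan-4-ones, driven by loss of hexamethyldisiloxane; the acetal carbon C2 is formed racemic, which is of no consequence because step 7 erases and resets it.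

**Step 6**
Reactants: 9 rac-7-[(tert-butyldimethylsilyl)oxy]-2-[3-[(tert-butyldimethylsilyl)oxy]-4-methoxy-5-(3-methylbut-2-en-1-yl)phenyl]-4H-1,3-benzodioxin-4-one
Product: 10 rac-7-[(tert-butyldimethylsilyl)oxy]-2-[3-[(tert-butyldimethylsilyl)oxy]-4-methoxy-5-(3-methylbut-2-en-1-yl)phenyl]-4-methylidene-4H-1,3-benzodioxine
Conditions: Cp2TiMe2 (2.5 equiv), toluene–THF, 65 °C, dark; filtration through basic alumina (hexane, 1% Et3N)
Reagents that add atoms: dimethyltitanocene Cp2TiMe2, C[Ti+2]C.c1cc[cH-]c1.c1cc[cH-]c1
Why: Petasis methylenation: thermolysis of Cp2TiMe2 gives Cp2Ti=CH2, which olefinates the lactone carbonyl group by [2+2] cycloaddition and cycloreversion under conditions that are neither acidic nor basic, as known for 1,3-dioxan-4-ones, so the acylal, the aryl silyl ethers and the trisubstituted prenyl alkene should survive.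

**Step 7**
Reactants: 10 rac-7-[(tert-butyldimethylsilyl)oxy]-2-[3-[(tert-butyldimethylsilyl)oxy]-4-methoxy-5-(3-methylbut-2-en-1-yl)phenyl]-4-methylidene-4H-1,3-benzodioxine
Product: 12 (2S)-7-[(tert-butyldimethylsilyl)oxy]-2-[3-[(tert-butyldimethylsilyl)oxy]-4-methoxy-5-(3-methylbut-2-en-1-yl)phenyl]-2,3-dihydro-4H-chromen-4-one, via oxocarbenium enol ion pair 11 (not isolated)
Conditions: 3,3'-bis(2,4,6-triisopropylphenyl)-1,1'-binaphthalene-2,2'-diyl N-triflylphosphoramide (5 mol %, enantiomer chosen for (2S)-12), 4 Å MS, toluene, −60 to −30 °C; then Et3N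
Reagents that add atoms: none
Why: Proposed new method: a catalytic enantioselective Petasis–Ferrier (1,3 O-to-C) rearrangement in which the chiral acid protonates the enol-ether oxygen O3 of 10, the C2–O3 acetal bond ionises to the O-aryl oxocarbenium ion bearing the ortho enol (11, a contact ion pair with the chiral phosphoramide anion), the enol carbon attacks the oxocarbenium carbon and the protonated ketone returns the proton to the catalyst; the closest known reaction types are the aluminium-Lewis-acid Petasis–Ferrier rearrangement of 4-methylidene-1,3-dioxanes to tetrahydropyran-4-ones and the chiral-phosphoric-acid-catalysed aza-Petasis–Ferrier rearrangement of hemiaminal vinyl ethers. Ring C is closed by a 6-(enolendo)-endo-trig aldol-type addition that forms the C2–C3 bond. The C2 configuration of racemic 10 is erased in the planar oxocarbenium ion, so both enantiomers converge, and the new C2 stereocentre is set by the catalyst alone: the anion hydrogen-bonds the enol O–H and covers one face of the C=O+ unit inside the pocket made by the 2,4,6-triisopropylphenyl groups. The step needs C- over O-recombination (O-closure only returns 10, C-closure is irreversible because it ends in the ketone), C2–O3 over C2–O1 ionisation (the latter is reversible and leads nowhere) and no achiral background reaction, which the low temperature, the sieves and the acid-free isolation of 10 are meant to secure. A weak catalytic acid should suffice because the C2 cation is stabilised twice, by O1 and by the 4-methoxyaryl ring B. The weakly basic ketone 12 should release the catalyst and, having no free phenol, should not open to the chalcone or racemise under these conditions.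

**Step 8**
Reactants: 12 (2S)-7-[(tert-butyldimethylsilyl)oxy]-2-[3-[(tert-butyldimethylsilyl)oxy]-4-methoxy-5-(3-methylbut-2-en-1-yl)phenyl]-2,3-dihydro-4H-chromen-4-one
Product: 13 erylatissin C, (2S)-7-hydroxy-2-[3-hydroxy-4-methoxy-5-(3-methylbut-2-en-1-yl)phenyl]-2,3-dihydro-4H-chromen-4-one
Conditions: Bu4NF (2.4 equiv), AcOH (2.6 equiv), THF, 0 °C
Reagents that add atoms: none
Why: Fluoride cleavage of the two aryl silyl ethers; the acetic acid buffer keeps the phenoxide concentration low, so base-induced retro-oxa-Michael opening to the 2'-hydroxychalcone, the path by which flavanones racemise at C2, should be suppressed, and the prenyl group is inert.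

**Compound list**
1 | 3-bromo-4,5-dihydroxybenzaldehyde | O=Cc1cc(O)c(O)c(Br)c1 | starting material
2 | 3-bromo-5-hydroxy-4-methoxybenzaldehyde | COc1c(O)cc(C=O)cc1Br | intermediate
3 | 3-bromo-5-[(tert-butyldimethylsilyl)oxy]-4-methoxybenzaldehyde | COc1c(O[Si](C)(C)C(C)(C)C)cc(C=O)cc1Br | intermediate
4 | 3-[(tert-butyldimethylsilyl)oxy]-4-methoxy-5-(3-methylbut-2-en-1-yl)benzaldehyde | COc1c(O[Si](C)(C)C(C)(C)C)cc(C=O)cc1CC=C(C)C | intermediate
5 | 2,4-dihydroxybenzoic acid | OC(=O)c1ccc(O)cc1O | starting material
6 | tert-butyldimethylsilyl 4-[(tert-butyldimethylsilyl)oxy]-2-hydroxybenzoate (not isolated) | CC(C)(C)[Si](C)(C)OC(=O)c1ccc(O[Si](C)(C)C(C)(C)C)cc1O | intermediate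
7 | 4-[(tert-butyldimethylsilyl)oxy]-2-hydroxybenzoic acid | OC(=O)c1ccc(O[Si](C)(C)C(C)(C)C)cc1O | intermediate
8 | trimethylsilyl 4-[(tert-butyldimethylsilyl)oxy]-2-[(trimethylsilyl)oxy]benzoate (not isolated) | C[Si](C)(C)OC(=O)c1ccc(O[Si](C)(C)C(C)(C)C)cc1O[Si](C)(C)C | intermediate
9 | rac-7-[(tert-butyldimethylsilyl)oxy]-2-[3-[(tert-butyldimethylsilyl)oxy]-4-methoxy-5-(3-methylbut-2-en-1-yl)phenyl]-4H-1,3-benzodioxin-4-one (racemic at C2) | COc1c(O[Si](C)(C)C(C)(C)C)cc(C2OC(=O)c3ccc(O[Si](C)(C)C(C)(C)C)cc3O2)cc1CC=C(C)C | intermediate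
10 | rac-7-[(tert-butyldimethylsilyl)oxy]-2-[3-[(tert-butyldimethylsilyl)oxy]-4-methoxy-5-(3-methylbut-2-en-1-yl)phenyl]-4-methylidene-4H-1,3-benzodioxine (racemic at C2) | COc1c(O[Si](C)(C)C(C)(C)C)cc(C2OC(=C)c3ccc(O[Si](C)(C)C(C)(C)C)cc3O2)cc1CC=C(C)C | intermediate
11 | O-aryl oxocarbenium ion carrying the ortho 1-hydroxyvinyl (enol) group, as its ion pair with the catalyst anion (not isolated) | COc1c(O[Si](C)(C)C(C)(C)C)cc(C=[O+]c2cc(O[Si](C)(C)C(C)(C)C)ccc2C(O)=C)cc1CC=C(C)C | intermediate
12 | (2S)-7-[(tert-butyldimethylsilyl)oxy]-2-[3-[(tert-butyldimethylsilyl)oxy]-4-methoxy-5-(3-methylbut-2-en-1-yl)phenyl]-2,3-dihydro-4H-chromen-4-one | COc1c(O[Si](C)(C)C(C)(C)C)cc([C@@H]2CC(=O)c3ccc(O[Si](C)(C)C(C)(C)C)cc3O2)cc1CC=C(C)C | intermediate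
13 | erylatissin C, (2S)-7-hydroxy-2-[3-hydroxy-4-methoxy-5-(3-methylbut-2-en-1-yl)phenyl]-2,3-dihydro-4H-chromen-4-one | COc1c(O)cc([C@@H]2CC(=O)c3ccc(O)cc3O2)cc1CC=C(C)C | target

**Step count**
Total: 8 steps. Longest linear sequence: 7 steps (steps 1, 2, 3, 5, 6, 7, 8).

**Steps most likely to fail**

Step 7 (the proposed new method). What may go wrong: insufficient facial discrimination in the ion pair, an achiral background rearrangement, or C-protonation of the enol ether followed by hydrolytic loss of the acetal. The fallback uses known chemistry, sets out from 4 and 7 and comes back at 12. Acid 7 is esterified (Me3SiCHN2, MeOH–toluene) to methyl 4-[(tert-butyldimethylsilyl)oxy]-2-hydroxybenzoate F1. Claisen condensation of F1 with the lithium enolate of tert-butyl acetate (LiN(iPr)2 in excess, THF, −78 → 0 °C) should give tert-butyl 3-{4-[(tert-butyldimethylsilyl)oxy]-2-hydroxyphenyl}-3-oxopropanoate F2. Knoevenagel condensation of F2 with aldehyde 4 (piperidinium acetate, toluene, 4 Å MS) should give the alkylidene β-ketoester tert-butyl 2-{4-[(tert-butyldimethylsilyl)oxy]-2-hydroxybenzoyl}-3-[3-[(tert-butyldimethylsilyl)oxy]-4-methoxy-5-(3-methylbut-2-en-1-yl)phenyl]prop-2-enoate F3 as an E/Z mixture. A quinine- or quinidine-derived bifunctional thiourea (10 mol %, toluene, −25 °C), the pseudoenantiomer being chosen for the 2S series, then effects the enantioselective intramolecular oxa-Michael addition to tert-butyl (2S)-7-[(tert-butyldimethylsilyl)oxy]-2-[3-[(tert-butyldimethylsilyl)oxy]-4-methoxy-5-(3-methylbut-2-en-1-yl)phenyl]-4-oxo-3,4-dihydro-2H-chromene-3-carboxylate F4 (C3 epimers and enol form). TsOH in toluene at 80 °C cleaves the tert-butyl ester and decarboxylates to 12; this last operation has to be watched for acid-induced migration of the prenyl double bond.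

Step 6. What may go wrong: premature ionisation of the enol acetal on Lewis-acidic titanocene residues or on the adsorbent, which would rearrange it racemically or hydrolyse it before the chiral catalyst sees it. The fallback uses this lability instead of fighting it, sets out from 9 and comes back at 12. Compound 9 is methylenated as in step 6 and, without isolation of 10, the solution is treated with Me2AlCl at −78 °C (the classical aluminium-mediated Petasis–Ferrier rearrangement) to give the racemic flavanone rac-7-[(tert-butyldimethylsilyl)oxy]-2-[3-[(tert-butyldimethylsilyl)oxy]-4-methoxy-5-(3-methylbut-2-en-1-yl)phenyl]-2,3-dihydro-4H-chromen-4-one F5. The racemate is resolved by asymmetric transfer hydrogenation with RuCl(p-cymene)[(R,R)-TsDPEN] or its (S,S) antipode (HCO2H–Et3N, EtOAc, rt), whichever reduces the 2R ketone faster. The 2R enantiomer is converted into the cis alcohol (2R,4R)-7-[(tert-butyldimethylsilyl)oxy]-2-[3-[(tert-butyldimethylsilyl)oxy]-4-methoxy-5-(3-methylbut-2-en-1-yl)phenyl]-3,4-dihydro-2H-chromen-4-ol F6, and unreacted 12 is separated from it by chromatography.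

Step 3. What may go wrong: allyl transposition during transmetalation and reductive elimination, leading to the branched 1,1-dimethylallyl isomer, or addition of the allylic stannane to the formyl group. The fallback builds the prenyl group in two stages, sets out from 3 and comes back at 4. Stille coupling of 3 with allyltributylstannane (Pd(PPh3)4, toluene, 110 °C), which has no regiochemical ambiguity, should give 3-allyl-5-[(tert-butyldimethylsilyl)oxy]-4-methoxybenzaldehyde F7. Cross-metathesis of F7 with 2-methylbut-2-ene (co-solvent) and the second-generation Grubbs catalyst in CH2Cl2 at 40 °C then converts the allyl group into the prenyl group of 4.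

**Further compounds**
F1 | step 7 | methyl 4-[(tert-butyldimethylsilyl)oxy]-2-hydroxybenzoate | COC(=O)c1ccc(O[Si](C)(C)C(C)(C)C)cc1O
F2 | step 7 | tert-butyl 3-{4-[(tert-butyldimethylsilyl)oxy]-2-hydroxyphenyl}-3-oxopropanoate | CC(C)(C)OC(=O)CC(=O)c1ccc(O[Si](C)(C)C(C)(C)C)cc1O
F3 | step 7 | tert-butyl 2-{4-[(tert-butyldimethylsilyl)oxy]-2-hydroxybenzoyl}-3-[3-[(tert-butyldimethylsilyl)oxy]-4-methoxy-5-(3-methylbut-2-en-1-yl)phenyl]prop-2-enoate (E/Z mixture) | COc1c(O[Si](C)(C)C(C)(C)C)cc(C=C(C(=O)OC(C)(C)C)C(=O)c2ccc(O[Si](C)(C)C(C)(C)C)cc2O)cc1CC=C(C)C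
F4 | step 7 | tert-butyl (2S)-7-[(tert-butyldimethylsilyl)oxy]-2-[3-[(tert-butyldimethylsilyl)oxy]-4-methoxy-5-(3-methylbut-2-en-1-yl)phenyl]-4-oxo-3,4-dihydro-2H-chromene-3-carboxylate (C3 not defined) | COc1c(O[Si](C)(C)C(C)(C)C)cc([C@@H]2C(C(=O)OC(C)(C)C)C(=O)c3ccc(O[Si](C)(C)C(C)(C)C)cc3O2)cc1CC=C(C)C
F5 | step 6 | rac-7-[(tert-butyldimethylsilyl)oxy]-2-[3-[(tert-butyldimethylsilyl)oxy]-4-methoxy-5-(3-methylbut-2-en-1-yl)phenyl]-2,3-dihydro-4H-chromen-4-one | COc1c(O[Si](C)(C)C(C)(C)C)cc(C2CC(=O)c3ccc(O[Si](C)(C)C(C)(C)C)cc3O2)cc1CC=C(C)C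
F6 | step 6 | (2R,4R)-7-[(tert-butyldimethylsilyl)oxy]-2-[3-[(tert-butyldimethylsilyl)oxy]-4-methoxy-5-(3-methylbut-2-en-1-yl)phenyl]-3,4-dihydro-2H-chromen-4-ol | COc1c(O[Si](C)(C)C(C)(C)C)cc([C@H]2C[C@@H](O)c3ccc(O[Si](C)(C)C(C)(C)C)cc3O2)cc1CC=C(C)C
F7 | step 3 | 3-allyl-5-[(tert-butyldimethylsilyl)oxy]-4-methoxybenzaldehyde | COc1c(O[Si](C)(C)C(C)(C)C)cc(C=O)cc1CC=C
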